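At early times reagent is filling up from none dissolved at the start, and the quick number asked for is a matter of how much reagent the substrate has met by 80 s.

    substrate ⇌ reactive form (K1 = 0.019, k1 = 0.0401 s⁻¹)
    reagent + reactive form → product (k2 = 98.8 M⁻¹ s⁻¹)
    gas ⇌ reagent, rate k3*(csat - [reagent]) (k3 = 0.0206 s⁻¹, csat = 0.51 mM)

| flask | substrate | gas | time |
|---|---|---|---|
| Monday's | 0.0010 M | 0.51 mM (held) | 80 s |
| Thursday's | 0.0015 M | 0.51 mM (held) | 80 s |
| Tuesday's | 0.0025 M | 0.51 mM (held) | 80 s |

- [product] at the end for Monday's, Thursday's, Tuesday's, in this order
- how that number moves from the first to the last of them (hardly changes / rises all the way / falls, then rises / rises, then falls / falls all the way)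

- at the start none of reagent is dissolved
- "hardly changes" means that all values lie within two and a half points (for a concentration: within two and a half percent of the largest)
- run time (Monday's): 80 s

1. Substrate and reactive form relax together with a half-life of 0.322 s, far shorter than the 48.5 s that characterises the filling of reagent, and the back step at 2.11 s⁻¹ is faster than capture at saturation, 0.0504 s⁻¹. So the two form one pool with 1.86% of it as reactive form.

2. That pool falls pseudo-first-order in reagent, with a coefficient equal to the reagent level times the capture constant, which is the reactive form's share of the pool times the rate constant of the second step: 1.84 M⁻¹ s⁻¹.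

3. The fraction left of the pool is then the exponential of minus the capture constant times the exposure, the area under the reagent curve. In Monday's flask reagent climbs with coefficient 0.0224 s⁻¹ toward 4.68 × 10⁻⁴ M, which gives an exposure of 0.0201 M·s, a fraction left of 96.4% and Monday's product at 0.0363 mM.

4. The same reckoning leaves a fraction of 96.4% in Thursday's flask and 96.6% in Tuesday's, which gives product at 0.0535 mM and 0.0860 mM, so from Monday's flask to Tuesday's the number rises all the way. In Tuesday's flask the substrate's pull on reagent is a quarter of the transfer coefficient, so product rises a little less steeply than the charge.

5. The forecast stands at 3.500 × 10⁻⁵ M, 5.200 × 10⁻⁵ M and 8.300 × 10⁻⁵ M, and says the number rises all the way, with reagent that “is only modestly pulled down by the reaction”; its first point lies a little below this reckoning's.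

The flasks give 3.58 × 10⁻⁵ M, 5.28 × 10⁻⁵ M and 8.51 × 10⁻⁵ M, so the number rises all the way. In Monday's flask at 80.0 s, reagent stands at 3.91 × 10⁻⁴ M and, each step taken net, is made 3.59 times faster than it is used. The capture constant serves again in Tuesday's flask at 800 s: with reagent at the 4.53 × 10⁻⁴ M read there, taken over that time less the 48.5 s of filling, the fraction left comes to 53.4%, and Tuesday's flask then holds 54.9% of its charge as substrate and reactive form.

(All constants belong to no real substance; the run is a simulation.)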